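The numbers in the tables are simulated with made-up constants, and the scatter is random.

Friday's flask, charged with more G than Wednesday's, holds a smaller fraction of its Q at 8.00 h, 71.3 % against 79.8 %, from the same Q charge.

common to all: Q 0.62 M

| flask | G | remark | time |
|---|---|---|---|
| Wednesday's | 1.7 M | run made earlier |  |
| Friday's | 2.7 M | run made earlier |  |
| flask | 1.24 M |  | 8.0 h |

| run | time / h | Q / % | L / % |
|---|---|---|---|
| Wednesday's | 0.667 | 96.0 | 0.5 |
| Wednesday's | 1.00 | 93.9 | 0 |
| Wednesday's | 1.33 | 94.5 | 2.7 |
| Wednesday's | 2.50 | 92.4 | 4.2 |
| Wednesday's | 3.00 | 90.9 | 5.5 |
| Wednesday's | 5.00 | 84.8 | 9.3 |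
| Wednesday's | 8.00 | 79.8 | 16.9 |
| Friday's | 0.667 | 95.1 | 1.1 |
| Friday's | 1.00 | 94.3 | 2.0 |
| Friday's | 1.33 | 93.7 | 3.1 |
| Friday's | 2.50 | 87.7 | 6.7 |
| Friday's | 3.00 | 87.5 | 9.6 |
| Friday's | 5.00 | 77.5 | 16.2 |
| Friday's | 8.00 | 71.3 | 25.7 |

(readings scatter by 1 percentage point)

1. why nothing more happens at 8.0 h, or that something still does (forward and back rates have come level / all of Q has reacted / G has run out first / it is still moving)
2. share of the Q used up at 8.0 h
3. L at 8.0 h, in percent of the Q charged

- percent here means Q units held: one L counts as two
- on the list of suspects stand: G + E -> X; Q <-> E; Q + X -> L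
- the reaction counts as stopped when no species that holds the Q changes by six tenths of a point or more over the second half of the time

The new flask has less G than Wednesday's, so Wednesday's conversion of 20.2 % is a first ceiling. A straight line through the two conversions, carried down to the new G, tightens it to 16.3 %, and such a line runs high on a fall that bends. For the floor, both runs have lost a similar part by 0.667 h (96.0 % and 95.1 % left) despite their different G, so scaling Wednesday's whole conversion by the ratio of G cuts too much and gives 14.7 %. Both edges rest on readings with a scatter of 1 percentage point, and the line, carried beyond the two runs, magnifies it.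

Inside the bracket, my own reckoning takes G as constant, being charged above Q, which makes the fall of the fraction q pseudo-first-order. The carried quantity is the G-slope, the drop in ln q per unit of G and per hour between two flasks read at the same hour, here read off the last readings of the two runs as 0.0141 L mol⁻¹ h⁻¹; the early loss cancels in it. Stepping from Wednesday's q to the new G gives q = 84.0 %, so conversion 16.0 %. Wednesday's gap between conversion and L, 3.3 points, then leaves L at 12.7 %. Over the second half of the time q in the new flask still falls, by this reckoning, by 6.1 points, which counts as moving.

The forecast says it is still moving, with conversion 16 % (14 % to 18.5 %) and L 13 % (11 % to 14.5 %), on the ground that “the decay is first order in Q and in G”. Its conversion lies inside the bracket.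

In the flask it is still moving, with conversion 16.4 % and L 13.0 %; the conversion stands just above the tightened ceiling, within the scatter.

    G + E → X (k = 0.245 L mol⁻¹ h⁻¹)
    Q ⇌ E (K = 0.0330, k = 8.48 h⁻¹)
    Q + X → L (k = 2.61 L mol⁻¹ h⁻¹)

Two things act together in keeping the flask moving at this hour: E returns to Q, and the reading comes early. Without that return the conversion goes from 16.4 % to 100 %, and at ten times the hour it reaches 75.3 %. For the same flask left until 2.0 h, the G-slope steps q back up and gives conversion 6.68 %; the computed flask gives 6.30 %.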